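**Plan**

- Rings: A is the benzo ring of the chroman, C the pyran ring, B the 2-phenyl group, D the pendant 6-hydroxy-2,4-dimethoxy-3-methylphenyl ring.
- Retrosynthesis, in order: the ring D O–pivaloyl bond is cut first (protecting group). Ring C is then cut at C4–C4a and O1–C2 together, back to the O-cinnamyl ether of a bibenzyl phenol. The bridge is cut last at the ring D–CH2 bond, back to a ring D aryl iodide and a ring A arylacetylene.
- Forward: the ring D iodide (from 2,6-dimethoxytoluene) and the ring A alkyne (from 2-hydroxy-4,6-dimethoxybenzaldehyde) are joined by Sonogashira coupling. Hydrogenation gives the ethylene bridge and frees the ring A phenol, which is O-cinnamylated. Ring C is formed last, then the pivalate is removed.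
- Enabling feature: ring A is a phloroglucinol-type ring whose O1 and only free ortho carbon C4a form a C,O-bis-nucleophile. It is matched by a cinnamyl unit whose allylic C4 and benzylic C2 (next to ring B) are the two electrophilic ends. C8 is already blocked by the bridge.
- Stereochemistry: the only stereocentre, C2 (S), is set in the ring C-forming step by a chiral confined Brønsted acid (catalyst control, stereoconvergent from all cinnamyl isomers).

Key step: step 9

Assumption: the enantiomer of the imidodiphosphorimidate catalyst that delivers the (2S) product is identified in a first screen, and step 9 is written for it.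

**Step 1**
Reactants: 1 2,6-dimethoxytoluene
Product: 3 3,5-dimethoxy-4-methylphenol, via arylboronate 2 (not isolated)
Conditions: [Ir(OMe)(cod)]2 (1.5 mol%), 4,4'-di-tert-butyl-2,2'-bipyridine (3 mol%), B2pin2 (1.0 equiv), THF, 80 °C; then KHSO5 (Oxone), acetone/H2O, rt
Reagents that add atoms: bis(pinacolato)diboron, CC1(C)OB(OC1(C)C)B1OC(C)(C)C(C)(C)O1 (boron in 2); potassium peroxymonosulfate, [K+].[O-]S(=O)(=O)OO (oxygen in 3)
Why: Iridium-catalysed aromatic C–H borylation is sterically controlled and should go to C4 of 1, the only ring C–H without an ortho substituent, and the boronate 2 is then oxidised in the same flask to the phenol (one-pot C–H borylation–oxidation).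

**Step 2**
Reactants: 3 3,5-dimethoxy-4-methylphenol
Product: 4 2-iodo-3,5-dimethoxy-4-methylphenol
Conditions: NIS (1.0 equiv), MeCN, −20 °C to 0 °C, dark
Reagents that add atoms: N-iodosuccinimide, O=C1CCC(=O)N1I
Why: Electrophilic aromatic iodination of the highly activated phenol: the para position is blocked by the methyl group and the two ortho positions are equivalent, so a single mono-iodide is expected when one equivalent of NIS is used cold.

**Step 3**
Reactants: 4 2-iodo-3,5-dimethoxy-4-methylphenol
Product: 5 2-iodo-3,5-dimethoxy-4-methylphenyl pivalate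
Conditions: PivCl, Et3N, DMAP (cat.), CH2Cl2, 0 °C to rt
Reagents that add atoms: pivaloyl chloride, CC(C)(C)C(Cl)=O
Why: Standard DMAP-catalysed O-acylation; the pivalate masks the ring D phenol, lowers the nucleophilicity of ring D for the later acid step and is expected to survive the amine base, hydrogenation, K2CO3 and acid conditions ahead.

**Step 4**
Reactants: 6 2-hydroxy-4,6-dimethoxybenzaldehyde
Product: 7 2-(benzyloxy)-4,6-dimethoxybenzaldehyde
Conditions: BnBr, K2CO3, DMF, 60 °C
Reagents that add atoms: benzyl bromide, BrCc1ccccc1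
Why: Williamson ether synthesis; the benzyl ether keeps the ring A phenol from cyclising onto the alkyne during the coupling and is removed later in the hydrogenation that also saturates the bridge.

**Step 5**
Reactants: 7 2-(benzyloxy)-4,6-dimethoxybenzaldehyde
Product: 8 1-(benzyloxy)-2-ethynyl-3,5-dimethoxybenzene
Conditions: dimethyl (1-diazo-2-oxopropyl)phosphonate (1.5 equiv), K2CO3 (2 equiv), MeOH, rt to 40 °C
Reagents that add atoms: dimethyl (1-diazo-2-oxopropyl)phosphonate (Ohira–Bestmann reagent), COP(=O)(OC)C(=[N+]=[N-])C(C)=O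
Why: Seyferth–Gilbert homologation in its Ohira–Bestmann form turns the aldehyde into the terminal alkyne under mild carbonate conditions that leave the benzyl and methyl ethers untouched.

**Step 6**
Reactants: 5 2-iodo-3,5-dimethoxy-4-methylphenyl pivalate; 8 1-(benzyloxy)-2-ethynyl-3,5-dimethoxybenzene
Product: 9 2-{[2-(benzyloxy)-4,6-dimethoxyphenyl]ethynyl}-3,5-dimethoxy-4-methylphenyl pivalate
Conditions: Pd(PPh3)2Cl2 (5 mol%), CuI (5 mol%), Et3N/DMF (1:2), degassed, 60 °C, slow addition of 8
Reagents that add atoms: none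
Why: Sonogashira coupling joins the aryl iodide of ring D to the terminal alkyne and so creates the two-carbon bridge between rings A and D; the aryl pivalate is inert to the palladium triphenylphosphine catalyst.

**Step 7**
Reactants: 9 2-{[2-(benzyloxy)-4,6-dimethoxyphenyl]ethynyl}-3,5-dimethoxy-4-methylphenyl pivalate
Product: 10 2-[2-(2-hydroxy-4,6-dimethoxyphenyl)ethyl]-3,5-dimethoxy-4-methylphenyl pivalate
Conditions: H2 (3 atm), 10% Pd/C, EtOAc/MeOH (1:1), rt
Reagents that add atoms: none
Why: Heterogeneous hydrogenation over Pd/C saturates the diarylalkyne to the ethylene bridge and hydrogenolyses the benzyl ether in the same operation, while the aryl pivalate and the methyl ethers are not affected.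

**Step 8**
Reactants: 10 2-[2-(2-hydroxy-4,6-dimethoxyphenyl)ethyl]-3,5-dimethoxy-4-methylphenyl pivalate; 11 (E)-cinnamyl bromide
Product: 12 2-[2-(2-{[(2E)-3-phenylprop-2-en-1-yl]oxy}-4,6-dimethoxyphenyl)ethyl]-3,5-dimethoxy-4-methylphenyl pivalate
Conditions: K2CO3 (2 equiv), acetone, reflux
Reagents that add atoms: none
Why: Williamson O-allylation of the single free phenol with the reactive allylic bromide under mild carbonate conditions, which a pivalate tolerates, installs the three-carbon unit on the ring A oxygen.

**Step 9**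
Reactants: 12 2-[2-(2-{[(2E)-3-phenylprop-2-en-1-yl]oxy}-4,6-dimethoxyphenyl)ethyl]-3,5-dimethoxy-4-methylphenyl pivalate
Product: 14 2-{2-[(2S)-5,7-dimethoxy-2-phenyl-3,4-dihydro-2H-chromen-8-yl]ethyl}-3,5-dimethoxy-4-methylphenyl pivalate, via o-cinnamylphenol 13 (not isolated)
Conditions: enantiopure imidodiphosphorimidate Brønsted acid (BINOL-derived IDPi with N-triflyl core, 3,3'-aryl groups chosen by screening, 5 mol%), CHCl3 (0.02 M), 4 Å molecular sieves, −20 °C to rt
Reagents that add atoms: none
Why: Proposed new method: the chiral strong Brønsted acid ionises the allylic C–O bond of 12 to a cinnamyl cation that stays ion-paired next to ring A, whose only free ortho carbon C4a attacks the CH2 terminus to give the o-cinnamylphenol 13 (C4–C4a bond, a formal [1,3] O-to-C shift), after which the acid protonates the styrene at C3 and the ring A oxygen adds to the benzylic carbon C2 (O1–C2 bond). The closest known reaction types are the Lewis or Brønsted acid-catalysed rearrangement–cyclisation of aryl allylic ethers and the acid-catalysed annulation of phenols with cinnamyl alcohols, both giving racemic chromans, and the imidodiphosphorimidate-catalysed asymmetric intramolecular hydroalkoxylation of alkenes, which have not yet been merged or applied to a flavan. Ring C closes by 6-endo-trig Markovnikov attack of O1 on C2, preferred over 5-exo attack on C3 because only C2 is stabilised as a benzylic cation by ring B. The new stereocentre C2 is set by the catalyst, whose confined chiral counter-anion should shield one face of the benzylic cation while the hydrogen-bonded phenol attacks the other, and the step is stereoconvergent because E and Z alkenes as well as any branched or O-bound cinnamyl isomers drain through this one ion pair. The step needs ring A over ring D and ortho over para selectivity: C8 is blocked by the ethylene bridge so only C4a alkylation can lead on to ring closure, the para (C6) adduct cannot cyclise and should revert by acid-catalysed retro-Friedel–Crafts exchange, and ring D is masked and deactivated as its pivalate.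

**Step 10**
Reactants: 14 2-{2-[(2S)-5,7-dimethoxy-2-phenyl-3,4-dihydro-2H-chromen-8-yl]ethyl}-3,5-dimethoxy-4-methylphenyl pivalate
Product: 15 2-{2-[(2S)-5,7-dimethoxy-2-phenyl-3,4-dihydro-2H-chromen-8-yl]ethyl}-3,5-dimethoxy-4-methylphenol
Conditions: NaOMe (20 mol%), MeOH/THF (3:1), 50 °C; aq. NH4Cl
Reagents that add atoms: none
Why: Base-catalysed transesterification (methanolysis) of the aryl pivalate releases the ring D phenol; the chroman, the methyl ethers and the C2 stereocentre are not touched by methoxide.

**Compound list**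

1 | 2,6-dimethoxytoluene (1,3-dimethoxy-2-methylbenzene) | COc1cccc(OC)c1C | starting material
2 | 2-(3,5-dimethoxy-4-methylphenyl)-4,4,5,5-tetramethyl-1,3,2-dioxaborolane | COc1cc(B2OC(C)(C)C(C)(C)O2)cc(OC)c1C | intermediate
3 | 3,5-dimethoxy-4-methylphenol | COc1cc(O)cc(OC)c1C | intermediate
4 | 2-iodo-3,5-dimethoxy-4-methylphenol | COc1cc(O)c(I)c(OC)c1C | intermediate
5 | 2-iodo-3,5-dimethoxy-4-methylphenyl pivalate (2,2-dimethylpropanoate) | COc1cc(OC(=O)C(C)(C)C)c(I)c(OC)c1C | intermediate
6 | 2-hydroxy-4,6-dimethoxybenzaldehyde | COc1cc(O)c(C=O)c(OC)c1 | starting material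
7 | 2-(benzyloxy)-4,6-dimethoxybenzaldehyde | COc1cc(OCc2ccccc2)c(C=O)c(OC)c1 | intermediate
8 | 1-(benzyloxy)-2-ethynyl-3,5-dimethoxybenzene | COc1cc(OCc2ccccc2)c(C#C)c(OC)c1 | intermediate
9 | 2-{[2-(benzyloxy)-4,6-dimethoxyphenyl]ethynyl}-3,5-dimethoxy-4-methylphenyl pivalate | COc1cc(OCc2ccccc2)c(C#Cc2c(OC(=O)C(C)(C)C)cc(OC)c(C)c2OC)c(OC)c1 | intermediate
10 | 2-[2-(2-hydroxy-4,6-dimethoxyphenyl)ethyl]-3,5-dimethoxy-4-methylphenyl pivalate | COc1cc(O)c(CCc2c(OC(=O)C(C)(C)C)cc(OC)c(C)c2OC)c(OC)c1 | intermediate
11 | (E)-cinnamyl bromide ((E)-(3-bromoprop-1-en-1-yl)benzene) | BrC/C=C/c1ccccc1 | starting material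
12 | 2-[2-(2-{[(2E)-3-phenylprop-2-en-1-yl]oxy}-4,6-dimethoxyphenyl)ethyl]-3,5-dimethoxy-4-methylphenyl pivalate | COc1cc(OC/C=C/c2ccccc2)c(CCc2c(OC(=O)C(C)(C)C)cc(OC)c(C)c2OC)c(OC)c1 | intermediate
13 | 2-(2-{2-hydroxy-4,6-dimethoxy-3-[(2E)-3-phenylprop-2-en-1-yl]phenyl}ethyl)-3,5-dimethoxy-4-methylphenyl pivalate | COc1cc(OC)c(C/C=C/c2ccccc2)c(O)c1CCc1c(OC(=O)C(C)(C)C)cc(OC)c(C)c1OC | intermediate
14 | 2-{2-[(2S)-5,7-dimethoxy-2-phenyl-3,4-dihydro-2H-chromen-8-yl]ethyl}-3,5-dimethoxy-4-methylphenyl pivalate | COc1cc(OC(=O)C(C)(C)C)c(CCc2c(OC)cc(OC)c3c2O[C@H](c2ccccc2)CC3)c(OC)c1C | intermediate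
15 | 2-{2-[(2S)-5,7-dimethoxy-2-phenyl-3,4-dihydro-2H-chromen-8-yl]ethyl}-3,5-dimethoxy-4-methylphenol | COc1cc(O)c(CCc2c(OC)cc(OC)c3c2O[C@H](c2ccccc2)CC3)c(OC)c1C | target

**Totals and risks**

Total step count: 10. Longest linear sequence: 8 steps (steps 1, 2, 3, 6, 7, 8, 9, 10).

Steps most likely to fail:

1. Step 9. The chiral ion pair may discriminate the two faces of the benzylic cation poorly. Turnover of the confined acid may be slow with the bulky bibenzyl substrate. Cinnamyl transfer to the para position C6 or to another molecule may not revert. Fallback, from 10 by known chemistry that makes the two bonds separately: ortho-specific formylation (MgCl2, Et3N, paraformaldehyde, MeCN, reflux) should give the salicylaldehyde F1. Wittig olefination with (benzoylmethylene)triphenylphosphorane (toluene, 90 °C) should give the (E)-enone F2. Hydrogenation of the C=C bond only (H2, Pd/C, EtOAc, rt, stopped after one equivalent) should give the ketone F3. Noyori transfer hydrogenation with RuCl(p-cymene)[(R,R)-TsDPEN] in HCO2H/Et3N should give the (R)-alcohol F4. Mitsunobu cyclisation (PPh3, DIAD, THF, 0 °C) then closes O1–C2 with inversion to the (2S)-chroman and comes back to the route at 14.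

2. Step 6. Oxidative addition and transmetalation may be slow at the doubly ortho-substituted, electron-rich partners, so that oxidative homocoupling of the alkyne takes over. Fallback, from 7 and 5, replacing the sp–sp2 coupling by an sp3–sp2 coupling: Wittig methylenation of 7 (Ph3PCH3Br, KOtBu, THF, 0 °C to rt) should give the styrene F5. Anti-Markovnikov hydroboration with 9-BBN (THF, rt) should give the alkylborane F6. This is coupled without isolation with iodide 5 (Pd(dppf)Cl2, aq. K3PO4, THF/DMF, 60 °C, B-alkyl Suzuki–Miyaura coupling) to the benzyl-protected bibenzyl F7. Hydrogenolysis (H2, 10% Pd/C, EtOAc/MeOH) then comes back to the route at 10.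

3. Step 5. Addition of the diazophosphonate anion to the doubly ortho-alkoxylated, electron-rich aldehyde may be sluggish, leaving the homologation incomplete. Fallback, from 7 by the Corey–Fuchs sequence: dibromo-olefination with the more reactive ylide (CBr4, PPh3, CH2Cl2, 0 °C) should give the dibromoalkene F8. Treatment with n-BuLi (2.2 equiv, THF, −78 °C, then aq. NH4Cl) induces bromine–lithium exchange and carbenoid rearrangement and comes back to the route at 8.

**Further compounds**

F1 | step 9 | 2-[2-(3-formyl-2-hydroxy-4,6-dimethoxyphenyl)ethyl]-3,5-dimethoxy-4-methylphenyl pivalate | COc1cc(OC)c(C=O)c(O)c1CCc1c(OC(=O)C(C)(C)C)cc(OC)c(C)c1OC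
F2 | step 9 | 2-(2-{2-hydroxy-4,6-dimethoxy-3-[(1E)-3-oxo-3-phenylprop-1-en-1-yl]phenyl}ethyl)-3,5-dimethoxy-4-methylphenyl pivalate | COc1cc(OC)c(/C=C/C(=O)c2ccccc2)c(O)c1CCc1c(OC(=O)C(C)(C)C)cc(OC)c(C)c1OC
F3 | step 9 | 2-{2-[2-hydroxy-4,6-dimethoxy-3-(3-oxo-3-phenylpropyl)phenyl]ethyl}-3,5-dimethoxy-4-methylphenyl pivalate | COc1cc(OC)c(CCC(=O)c2ccccc2)c(O)c1CCc1c(OC(=O)C(C)(C)C)cc(OC)c(C)c1OC
F4 | step 9 | 2-(2-{2-hydroxy-3-[(3R)-3-hydroxy-3-phenylpropyl]-4,6-dimethoxyphenyl}ethyl)-3,5-dimethoxy-4-methylphenyl pivalate | COc1cc(OC)c(CC[C@@H](O)c2ccccc2)c(O)c1CCc1c(OC(=O)C(C)(C)C)cc(OC)c(C)c1OC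
F5 | step 6 | 1-(benzyloxy)-2-ethenyl-3,5-dimethoxybenzene | COc1cc(OCc2ccccc2)c(C=C)c(OC)c1
F6 | step 6 | 9-{2-[2-(benzyloxy)-4,6-dimethoxyphenyl]ethyl}-9-borabicyclo[3.3.1]nonane | COc1cc(OCc2ccccc2)c(CCB2C3CCCC2CCC3)c(OC)c1
F7 | step 6 | 2-{2-[2-(benzyloxy)-4,6-dimethoxyphenyl]ethyl}-3,5-dimethoxy-4-methylphenyl pivalate | COc1cc(OCc2ccccc2)c(CCc2c(OC(=O)C(C)(C)C)cc(OC)c(C)c2OC)c(OC)c1
F8 | step 5 | 1-(benzyloxy)-2-(2,2-dibromoethenyl)-3,5-dimethoxybenzene | COc1cc(OCc2ccccc2)c(C=C(Br)Br)c(OC)c1
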